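## Structural features

The target, bis(2,3,6-tribromo-4,5-dihydroxybenzyl) ether, consists of two identical, fully substituted benzene rings (ring A and ring A′) joined through their C1 carbons by a CH2–O–CH2 chain. Counting from the benzylic carbon as C1, each ring carries bromine at C2, C3 and C6 and a catechol at the neighbouring carbons C4 and C5. There is no stereocentre and no stereogenic double bond, so no stereocentres stand next to each other. The problem is one of substitution pattern and functional-group tolerance. Three groups are fragile. The catechols are oxidised to ortho-quinones, above all as their anions in air; the benzylic ether lies para to the C4 oxygen and can ionise (quinone methide under base and heat, benzylic cation under acid, exchange in alcoholic solvents); and the six aryl bromides forbid hydrogenolysis, low-valent metals and organolithium reagents late in the route. The real difficulty is to place six substituents on each ring in a defined order and then to uncover four phenols without harming that ether. Electrophilic bromination of an oxygenated ring, the obvious entry, invites ipso attack at C1 and oxidation. The feature used instead is that C4 and C5 of ring A and ring A′ are adjacent heteroatom-bearing carbons flanked by C3–Br and C6–Br. They can be carried as C–F bonds of an electron-poor perhalogenated ring and turned into C–O bonds by addition–elimination after all bromines and the ether bridge are in place.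

## Logic of the disconnections

13 is traced back to 11 by cutting the four O–CH2 bonds that tie 2-(trimethylsilyl)ethyl groups to the phenolic oxygens. The cut is made there because these groups fall off under fluoride alone, with no acid, Lewis acid, oxidant or reductant. The gain is that the oxidisable catechols become neutral alkyl ethers for as long as possible. The demand on the forward step is a fourfold fluoride-triggered β-elimination at a temperature low enough that the C4 phenoxide does not expel the para benzylic oxygen, followed by an oxygen-free, alcohol-free, weakly acidic work-up.

11 is cut at the aryl C4–O and C5–O bonds of both rings, which leads to 7 and four equivalents of 8. This is the only disconnection in which the ring is the electrophile, so the bromines and the ether can all be present beforehand on a ring without donor groups. The gain is large: two oxygenated hexasubstituted rings become a perhalogenated bis-ether and a commercial alcohol, and no electron-rich ring ever meets electrophilic bromine. The demand is four consecutive substitutions through the alkoxide 9 and the half-way stage 10. The second exchange on each ring takes place next to a newly installed alkoxy group, and fluoride must leave in preference to bromide. A potassium alkoxide would be the obvious choice, but a β-silyl potassium alkoxide is prone to Peterson-type fragmentation, so the sodium salt is used.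

7 is cut at one benzylic C–O bond of the bridge, giving 4 and 5 (through the alkoxide 6). Because the molecule is symmetric, both partners come from one intermediate, which halves the problem. The demand is that 6 attacks the benzylic carbon of 4 and not an aryl C–F carbon, which is met by working in an ethereal solvent at low temperature.

5 is traced back to 4 by exchanging the benzylic C–O bond for C–Br. The gain is that the alcohol needs no separate synthesis. The demand is a hydrolysis free of hydroxide and alkoxide, so that the aryl fluorides are not attacked early.

4 is traced back to 3 by cutting the benzylic C–Br bond. The methyl group is the only site with abstractable hydrogen, so a radical bromination needs no selectivity beyond stopping at the monobromide, which the two ortho bromines favour.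

3 is cut at its three aryl C–Br bonds, giving 1 and 2. The three ring hydrogens of 1 are exactly the three positions that must carry bromine, so exhaustive substitution needs no regiocontrol. The demand is a brominating system strong enough for a ring that becomes more deactivated with each bromine, used in the dark so that the methyl group is left alone.

## Other disconnections considered

Alternative 1: The cut runs through C5–C6 and C6–C1 of each ring, so the bromine-bearing C6 is inserted as a one-carbon unit into a five-membered ring. In the forward sense a dihalocarbene (from a haloform and a tertiary alkoxide) would add to the tetrasubstituted enol-ether double bond of bis[(6-methoxy-1,4-dioxaspiro[4.4]non-6-en-7-yl)methyl] ether A2. The gem-dibromocyclopropane would open with loss of bromide and a proton, and acid would unmask the ketone, which tautomerises to the phenol of bis(2-bromo-4-hydroxy-3-methoxybenzyl) ether A1.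
- In its favour: the carbene meets an electron-rich alkene, C6–Br is set without any regiochemical question, and both oxygens are in the carbocycle from the start. On certainty of the oxygen pattern it is the better plan, since no nucleophile has to choose between C–F and C–Br and no second substitution next to a donor is needed.
- Against it here: two hindered tetrasubstituted alkenes must both react, and the allylic ether arm sits next to the cation formed on ring opening.
- The larger problem is that A1 is unfinished. Each ring lacks the bromines at C2 and C3 and carries a free phenol para to the benzylic ether, so the remaining brominations run on exactly the electron-rich ring that is prone to ipso attack at C1.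
- The methyl ether at C5 would then have to be cleaved by a strong Lewis acid, which the bridge is unlikely to survive.
- Step economy: A2 needs several steps and three operations follow A1, so the alternative is clearly longer than the six steps of the chosen plan.

Alternative 2: The cut runs through C3–C4 and C5–C6. C4 and C5 with both oxygens come from di-tert-butoxyethyne A5, and C1, C2, C3 and C6 come from the dioxide rings of bis[(2,4,5-tribromo-1,1-dioxothiophen-3-yl)methyl] ether A4. The forward step is a twofold cycloaddition with inverse electron demand, followed by cheletropic loss of the sulfonyl bridge, to give bis(2,3,6-tribromo-4,5-di-tert-butoxybenzyl) ether A3.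
- In its favour: the electronic match is very good (strongly electron-poor diene, strongly electron-rich alkyne), the alkyne is symmetric so there is no regiochemical question, and all six substituents of each ring are fixed in one convergent step. On these mechanistic points it is the equal of the chosen plan or better.
- It shares with the chosen plan the merit that no oxygenated ring is ever brominated.
- Against it: A5 is thermally labile, since ynol tert-butyl ethers lose an alkene on warming to give ketenes.
- A4 requires oxidation of two very electron-poor tribromothiophenes, which calls for unusually strong oxygen-transfer reagents.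
- The product A3 places two neighbouring tert-butoxy groups between bromines, a strain that should already slow the cycloaddition.
- The unmasking of A3 is acidic, which is the condition under which the para-oxygenated benzylic ether ionises, whereas 11 is opened by fluoride.
- Step economy: the linear sequence would be comparable to the chosen plan, but the total number of steps is higher because both partners must be made.

Alternative 3: The cut runs through C1–C6 and C2–C3. Each bromoalkyne unit of bis(3-bromoprop-2-yn-1-yl) ether A7 supplies C1 and C2, and 2,5-dibromo-3,4-dimethoxythiophene 1,1-dioxide A8 supplies C3 to C6 with both oxygens. Cycloaddition and loss of the sulfonyl bridge would give bis(2,3,6-tribromo-4,5-dimethoxybenzyl) ether A6.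
- In its favour: this is the shortest plan on paper. A7 is one step from a commercial diyne ether and already contains the bridge, and A8 is two steps from a commercial dialkoxythiophene. On step count and convergence up to A6 it is better than the chosen plan.
- Against it: the diene carries two donor groups and the dienophile is an unactivated haloalkyne, so neither normal nor inverse electron demand is well served. The temperatures needed are likely to decompose both partners.
- The decisive weakness is the end game. Four aryl methyl ethers between bromines must be cleaved, and the reagents that do this (boron trihalides, hard Lewis acids, hot thiolates) would also cleave the benzylic ether or attack the aryl bromides.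
- The chosen plan is longer by about one step but ends with a deprotection that is orthogonal to every other group in 13.

Key step: step 5

Remark on the chemistry: read from the benzylic carbon as C1, each ring of the target is 2,3,6-tribromo-4,5-dihydroxy. Compounds 7 and 11 carry the same pattern with F or OCH2CH2SiMe3 at C4 and C5, so their structures need no correction. Compounds 1, 2 and 8 and all reagents are assumed to be commercial.

## Route

Step 1
Reactants: 1 3,4-difluorotoluene; 2 bromine
Product: 3 2,3,6-tribromo-4,5-difluorotoluene
Conditions: Br2 (neat, excess), AlBr3 (10 mol %), dark, 0 to 45 °C; aq. Na2SO3
Reagents that add atoms: bromine (compound 2), BrBr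
Why: Exhaustive electrophilic aromatic bromination; each of the three ring hydrogens is ortho or para to fluorine or methyl, and Br2 with AlBr3 is the standard system for perbrominating toluenes, so all three open positions should be filled while the methyl group stays intact in the dark.

Step 2
Reactants: 3 2,3,6-tribromo-4,5-difluorotoluene
Product: 4 2,3,6-tribromo-4,5-difluorobenzyl bromide
Conditions: NBS (1.1 equiv), AIBN (5 mol %), PhCF3, 85 °C
Reagents that add atoms: N-bromosuccinimide, O=C1CCC(=O)N1Br
Why: Wohl–Ziegler radical bromination; the methyl group holds the only hydrogens of the molecule, and the two ortho bromines should hinder a second abstraction, so the monobromide is expected to dominate.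

Step 3
Reactants: 4 2,3,6-tribromo-4,5-difluorobenzyl bromide (half of the batch)
Product: 5 (2,3,6-tribromo-4,5-difluorophenyl)methanol
Conditions: CaCO3 (2 equiv), 1,4-dioxane/H2O 1:1, reflux
Reagents that add atoms: water, O
Why: Buffered solvolysis of a benzylic bromide; water is the only nucleophile and insoluble CaCO3 only takes up HBr, so no hydroxide or alkoxide is present that could attack the aryl C–F bonds.

Step 4
Reactants: 5 (2,3,6-tribromo-4,5-difluorophenyl)methanol; 4 2,3,6-tribromo-4,5-difluorobenzyl bromide
Product: 7 bis(2,3,6-tribromo-4,5-difluorobenzyl) ether, via sodium (2,3,6-tribromo-4,5-difluorophenyl)methanolate 6 (not isolated)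
Conditions: 5, NaH (1.05 equiv), THF, 0 °C; then 4 (1.0 equiv), Bu4NI (10 mol %), 0 °C to rt
Reagents that add atoms: none
Why: Williamson ether synthesis (bimolecular substitution at a primary benzylic carbon, helped by iodide exchange); in THF at or below room temperature benzylic displacement should far outrun attack of 6 on an aryl C–F carbon, which needs a dipolar solvent and heat.

Step 5
Reactants: 7 bis(2,3,6-tribromo-4,5-difluorobenzyl) ether; 8 2-(trimethylsilyl)ethanol
Product: 11 bis{2,3,6-tribromo-4,5-bis[2-(trimethylsilyl)ethoxy]benzyl} ether, via sodium 2-(trimethylsilyl)ethanolate 9 (not isolated), via bis{2,3,6-tribromo-4-fluoro-5-[2-(trimethylsilyl)ethoxy]benzyl} ether 10 (not isolated)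
Conditions: 8 (6 equiv), NaH (5.6 equiv), THF, 0 °C; then 7, THF/DMF 1:1, 0 °C to rt; then 55 °C, Ar, dark
Reagents that add atoms: 2-(trimethylsilyl)ethanol (compound 8), C[Si](C)(C)CCO
Why: Nucleophilic aromatic substitution by addition–elimination: alkoxide 9 adds to a C–F carbon of ring A or ring A′, the Meisenheimer anion is stabilised inductively by the three bromines (charge on C2, C4 and C6 for attack at C5, on C1, C3 and C5 for attack at C4), and fluoride leaves. The closest known reaction type is alkoxide-for-fluoride exchange on polyhalogenated fluoroarenes, in which C–F is displaced in preference to C–Br, together with the established use of 2-(trimethylsilyl)ethoxide as a masked hydroxide towards fluoroarenes. No ring is closed and no stereocentre is formed; the four bonds made are C4–O and C5–O of both rings. C5 (ortho, meta and para bromine) and C4 (one ortho and two meta bromines) should be of similar reactivity, so the half-way stage is written as 10, but its C4-substituted regioisomers would converge on 11 in the same way. The second exchange on each ring is the slow one; it is helped because the first silylethoxy group is flanked on both sides and twisted out of conjugation, so that it acts mainly as an inductive acceptor, and it is driven by the dipolar co-solvent and mild heating. The selectivity needed is fluoride over bromide displacement and over halophilic attack at bromine; rate-determining addition at the most polarised carbons secures the first, and the absence of any ring hydrogen (no aryl anion, hence no halogen migration), a hard oxygen nucleophile and the exclusion of light secure the second. Sodium as counter-ion and a ceiling of about 55 °C limit Peterson-type fragmentation of 9 to ethylene and silanolate, which would deliver a deactivating phenoxide.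

Step 6
Reactants: 11 bis{2,3,6-tribromo-4,5-bis[2-(trimethylsilyl)ethoxy]benzyl} ether
Product: 13 bis(2,3,6-tribromo-4,5-dihydroxybenzyl) ether, via tetracesium bis(2,3,6-tribromo-4,5-dioxidobenzyl) ether 12 (not isolated)
Conditions: CsF (12 equiv), DMF (degassed), Ar, 20 to 40 °C; then AcOH, 0 °C; EtOAc/H2O work-up without alcohols
Reagents that add atoms: none
Why: Fluoride-induced β-elimination of 2-(trimethylsilyl)ethyl ethers; fluoride attacks silicon, ethylene is expelled and the brominated aryloxide, a good leaving group, departs, so the cleavage should run near room temperature without acid, reductant or oxidant and leave the six aryl bromides and the bridge intact. Cold acetic acid then protonates 12 to the target 13 before the C4 phenoxide can expel the para benzylic oxygen.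

## Compound list

1 | 3,4-difluorotoluene | Cc1ccc(F)c(F)c1 | starting material
2 | bromine | BrBr | starting material
3 | 2,3,6-tribromo-4,5-difluorotoluene | Cc1c(Br)c(Br)c(F)c(F)c1Br | intermediate
4 | 2,3,6-tribromo-4,5-difluorobenzyl bromide | BrCc1c(Br)c(Br)c(F)c(F)c1Br | intermediate
5 | (2,3,6-tribromo-4,5-difluorophenyl)methanol | OCc1c(Br)c(Br)c(F)c(F)c1Br | intermediate
6 | sodium (2,3,6-tribromo-4,5-difluorophenyl)methanolate | [Na+].[O-]Cc1c(Br)c(Br)c(F)c(F)c1Br | intermediate
7 | bis(2,3,6-tribromo-4,5-difluorobenzyl) ether | Fc1c(F)c(Br)c(COCc2c(Br)c(F)c(F)c(Br)c2Br)c(Br)c1Br | intermediate
8 | 2-(trimethylsilyl)ethanol | C[Si](C)(C)CCO | starting material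
9 | sodium 2-(trimethylsilyl)ethanolate | [Na+].[O-]CC[Si](C)(C)C | intermediate
10 | bis{2,3,6-tribromo-4-fluoro-5-[2-(trimethylsilyl)ethoxy]benzyl} ether | C[Si](C)(C)CCOc1c(F)c(Br)c(Br)c(COCc2c(Br)c(Br)c(F)c(OCC[Si](C)(C)C)c2Br)c1Br | intermediate
11 | bis{2,3,6-tribromo-4,5-bis[2-(trimethylsilyl)ethoxy]benzyl} ether | C[Si](C)(C)CCOc1c(OCC[Si](C)(C)C)c(Br)c(COCc2c(Br)c(OCC[Si](C)(C)C)c(OCC[Si](C)(C)C)c(Br)c2Br)c(Br)c1Br | intermediate
12 | tetracesium bis(2,3,6-tribromo-4,5-dioxidobenzyl) ether | [Cs+].[Cs+].[Cs+].[Cs+].[O-]c1c([O-])c(Br)c(COCc2c(Br)c([O-])c([O-])c(Br)c2Br)c(Br)c1Br | intermediate
13 | bis(2,3,6-tribromo-4,5-dihydroxybenzyl) ether (CNP0246948.0) | Oc1c(O)c(Br)c(COCc2c(Br)c(O)c(O)c(Br)c2Br)c(Br)c1Br | target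

## Step count and least certain steps

Total step count: 6. Longest linear sequence: 6 steps (1 → 3 → 4 → 5 → 7 → 11 → 13); 4 is used in steps 3 and 4, and 8 enters in step 5.

Step 5 (key step). The most likely failure is stalling after the first exchange on each ring. The remaining C–F carbon then stands next to an alkoxy group, and forcing the conditions may open side paths: displacement of bromide, reductive loss of bromine through halophilic attack, or fragmentation of the alkoxide before it reacts. The fallback sets out from 10, isolated after the room-temperature stage as whichever monofluoro regioisomers form, and rejoins the route at 13.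
- The last fluoride on each ring need not become an ether. Acetohydroxamic acid with K2CO3 in DMSO at about 70 °C is a known hydroxide surrogate whose α-effect oxygen nucleophile is smaller and more nucleophilic than 9.
- It should give the O-aryl hydroxamate bis{4-(acetamidooxy)-2,3,6-tribromo-5-[2-(trimethylsilyl)ethoxy]benzyl} ether F1, which collapses in the flask by a Lossen-type fragmentation.
- After mild acid this gives bis{2,3,6-tribromo-4-hydroxy-5-[2-(trimethylsilyl)ethoxy]benzyl} ether F2. The phenoxide arises only in the last substitution on its ring, so its deactivating effect no longer matters.
- CsF in DMF under the conditions of step 6 then removes the two remaining silylethyl groups from F2 to give 13. Either regioisomer of the half-way stage converges on the same product.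

Step 6. What may go wrong is slow loss of the second silylethyl group on each ring, since the leaving group is then a catecholate dianion. Warming to compensate could cause air oxidation of the catecholate or expulsion of the benzylic oxygen by the C4 phenoxide. The fallback sets out from 11 and rejoins at 13.
- The fluoride cleavage is run in the presence of acetic anhydride (CsF, Ac2O, DMF), so that each phenoxide is acetylated as soon as it is released.
- This should give the stable, chromatographable bis(4,5-diacetoxy-2,3,6-tribromobenzyl) ether F3, with no electron-rich anion accumulating.
- Hydrazine acetate in DMF at 0 to 20 °C, a buffered and nearly neutral known method for aryl acetates, then frees the four phenols to give 13.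

Step 4. What may go wrong is slow substitution at the doubly ortho-substituted benzylic carbon, which would let alkoxide 6 attack aryl C–F carbons and form oligomeric aryl ethers. The fallback sets out from 5 and rejoins at 7, and it avoids any alkoxide.
- 5 is treated with trichloroacetonitrile and catalytic DBU in CH2Cl2 to give 2,3,6-tribromo-4,5-difluorobenzyl 2,2,2-trichloroacetimidate F4.
- F4 alkylates a second equivalent of 5 under catalytic triflic acid to give 7.
- In that case all of 4 would be hydrolysed in step 3.

Step 1. What may go wrong is incomplete bromination at the last and most hindered position, or Lewis-acid-induced scrambling of substituents when the reaction is forced. The fallback sets out from 1 and rejoins at 3, and it replaces the last two electrophilic brominations by deprotonation chemistry.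
- Mild monobromination (Br2, Fe powder, CH2Cl2, 0 °C) should stop at 2-bromo-4,5-difluorotoluene F5.
- LDA in THF at −78 °C removes the ring hydrogen between bromine and fluorine, and a quench with 2 should give 2,3-dibromo-4,5-difluorotoluene F6.
- A second LDA and bromine cycle at the last ring hydrogen, ortho to fluorine, then gives 3.

## Further compounds

F1 | step 5 | bis{4-(acetamidooxy)-2,3,6-tribromo-5-[2-(trimethylsilyl)ethoxy]benzyl} ether | C[Si](C)(C)CCOc1c(ONC(C)=O)c(Br)c(Br)c(COCc2c(Br)c(Br)c(ONC(C)=O)c(OCC[Si](C)(C)C)c2Br)c1Br
F2 | step 5 | bis{2,3,6-tribromo-4-hydroxy-5-[2-(trimethylsilyl)ethoxy]benzyl} ether | C[Si](C)(C)CCOc1c(O)c(Br)c(Br)c(COCc2c(Br)c(Br)c(O)c(OCC[Si](C)(C)C)c2Br)c1Br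
F3 | step 6 | bis(4,5-diacetoxy-2,3,6-tribromobenzyl) ether | CC(=O)Oc1c(OC(C)=O)c(Br)c(COCc2c(Br)c(OC(C)=O)c(OC(C)=O)c(Br)c2Br)c(Br)c1Br
F4 | step 4 | 2,3,6-tribromo-4,5-difluorobenzyl 2,2,2-trichloroacetimidate | N=C(OCc1c(Br)c(Br)c(F)c(F)c1Br)C(Cl)(Cl)Cl
F5 | step 1 | 2-bromo-4,5-difluorotoluene | Cc1cc(F)c(F)cc1Br
F6 | step 1 | 2,3-dibromo-4,5-difluorotoluene | Cc1cc(F)c(F)c(Br)c1Br
A1 | alternative 1 | bis(2-bromo-4-hydroxy-3-methoxybenzyl) ether | COc1c(O)ccc(COCc2ccc(O)c(OC)c2Br)c1Br
A2 | alternative 1 | bis[(6-methoxy-1,4-dioxaspiro[4.4]non-6-en-7-yl)methyl] ether | COC1=C(COCC3=C(OC)C4(CC3)OCCO4)CCC12OCCO2
A3 | alternative 2 | bis(2,3,6-tribromo-4,5-di-tert-butoxybenzyl) ether | CC(C)(C)Oc1c(OC(C)(C)C)c(Br)c(COCc2c(Br)c(OC(C)(C)C)c(OC(C)(C)C)c(Br)c2Br)c(Br)c1Br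
A4 | alternative 2 | bis[(2,4,5-tribromo-1,1-dioxothiophen-3-yl)methyl] ether | O=S1(=O)C(Br)=C(COCC2=C(Br)S(=O)(=O)C(Br)=C2Br)C(Br)=C1Br
A5 | alternative 2 | di-tert-butoxyethyne | CC(C)(C)OC#COC(C)(C)C
A6 | alternative 3 | bis(2,3,6-tribromo-4,5-dimethoxybenzyl) ether | COc1c(OC)c(Br)c(COCc2c(Br)c(OC)c(OC)c(Br)c2Br)c(Br)c1Br
A7 | alternative 3 | bis(3-bromoprop-2-yn-1-yl) ether | BrC#CCOCC#CBr
A8 | alternative 3 | 2,5-dibromo-3,4-dimethoxythiophene 1,1-dioxide | COC1=C(Br)S(=O)(=O)C(Br)=C1OC
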